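Remark on the chemistry: the C6–D3 axis of the target has only small ortho substituents (three hydroxyls and one hydrogen) and is taken to rotate freely, so the compound is treated as achiral and no axial configuration is set.

## Structural features

The target is apigenin with an aryl group on C6: a 4H-chromen-4-one (benzo ring A fused to pyranone ring C) with a 4-hydroxyphenyl ring B on C2, hydroxyls on C5 and C7, and a 4-hydroxybenzoic acid ring D bonded through its carbon D3 to C6. There is no stereocentre, so only the constitution has to be controlled, above all the position of ring D on ring A. Ring C is the fragile part: with a free 5-hydroxyl, hot protic acid or hot strong base can open the pyranone and close it onto the other ortho oxygen, which would move ring D from C6 to C8 (Wessely–Moser rearrangement), and the free polyphenol is easily oxidised in base. The real difficulty is the biaryl bond: C6 lies between the oxygen-bearing carbons C5 and C7, C8 is electronically similar, and the bond is flanked by three ortho oxygens. The key step uses the fact that O5 and the oxygen on D4 each stand ortho to one of the two carbons to be joined, so a single CH2 between them (O5–CH2–O–D4) holds D3 beside C6 and away from C8; forming C6–D3 then closes a seven-membered 1,3-dioxepine. O5 is also the one oxygen of the flavone that is easy to single out, because its hydrogen bond to the C4 carbonyl makes it the last hydroxyl to be alkylated, and the bridge then protects O5 and the D4 oxygen until the final step.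

## Logic of the disconnections

9 ⇒ 8. Four C–O bonds are cut: the two O–CH3 bonds at O7 and O4' and the two O–CH2 bonds of the bridge. One Lewis acid breaks all of them, so the bridge that served the key step is also the protecting group of two phenols. The gain is that the polar, oxidisable polyphenol exists only after the last step. The forward step must dealkylate without opening ring C, which excludes hot HBr or HI and points to BBr3 at low temperature.

8 ⇒ 7. The acyl C–O bond of the methyl ester is cut. The ester masks the acid during the base-mediated alkylation and the palladium step and comes with the purchasable ring D unit. It is removed at this stage and not last because in 7 O5 is still part of the bridge: if hydroxide opened ring C reversibly, it could only close again onto O1, so the aryl group cannot wander to C8. The demand is mild hydroxide only.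

7 ⇒ 6. The C6–D3 biaryl bond is cut, which opens the seven-membered ring; this is the strategic cut. The bond is hindered and an intermolecular reaction on ring A cannot be told to choose C6 over C8, whereas a bridge anchored on O5 reaches only C6. The gain is that 6 is a plain mixed acetal of two phenols with an unfunctionalised C6–H and bromine on D3. The demand is that palladium, after insertion into C–Br, cleaves the C6–H bond in a seven-membered closure faster than the bromide is reduced or reacts between molecules.

6 ⇒ 2 + 5. The O5–CH2 bond is cut. The electrophilic α-chloro ether is placed on the ring D half because that electron-poor ring survives the chlorinating reagent, which electron-rich ring A would not. The gain is two fragments of similar size, one of them a flavone with a single free hydroxyl. The demand is complete deprotonation of the chelated hydroxyl of 2 and immediate use of the water-sensitive 5.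

5 ⇒ 4. The C–Cl bond is exchanged for a C–S bond. 5 cannot be stored, whereas 4 is a stable O,S-acetal from which 5 is released on demand. The demand is chlorination at sulfur only, which the deactivated ring of 4 allows.

4 ⇒ 3. The O–CH2 bond is cut. 3 is purchasable and already has bromine ortho and the ester para to the hydroxyl, so ring D needs no aromatic substitution chemistry. The demand is a simple O-alkylation of a moderately nucleophilic phenoxide.

2 ⇒ 1. The two O–CH3 bonds at O7 and O4' are cut. 1 is a purchasable bulk flavone with the complete A–C–B skeleton, so no ring has to be built. The demand is control of stoichiometry so that methylation stops before the chelated O5.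

## Other disconnections considered

Alternative 1: The cut goes through ring C (O1–C8a and C4–C4a) and leaves the biaryl intact. In the forward sense an aryne released with CsF from the silyl triflate A2, which already carries ring D on the future C6, would add the carboxylate oxygen of 3-(4-methoxyphenyl)prop-2-ynoic acid A3 at C8a. The aryl anion at C4a would then take the acyl group from oxygen and give the ortho-hydroxyaryl ynone A1, which is closed 6-endo to the pyranone and deprotected.
- In its favour: it is convergent and metal-free, and the methoxy group next to C4a should steer the oxygen nucleophile to the remote aryne carbon C8a, so the acyl group lands where it is needed.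
- Against it here: the hindered C6–D3 bond and the C6/C8 question are not solved but moved into the preparation of A2, a pentasubstituted arene whose silyl and triflate groups must be installed beside a preformed tri-ortho-substituted biaryl. The aryl anion may also be protonated by the acid before the acyl shift, and A1 can close 5-exo to an aurone as well as 6-endo.
- Structure: this plan builds ring C, which the chosen plan buys ready-made.
- Mechanism: polar aryne chemistry against an organopalladium C–H arylation; both have good analogy, and neither is clearly the safer.
- Step economy: the preparation of A2 makes the route clearly longer.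
- Where it is better: the tert-butyl ester and methyl ethers of the cyclised product would fall in one BBr3 step, one step shorter than the two-step endgame chosen here.

Alternative 2: The cut takes ring D apart at D1–D2 and D5–D6. Forward, the flavone-substituted silyloxydiene A5 would add methyl propiolate A6 in a Diels–Alder reaction to give the cyclohexa-1,4-diene A4, followed by dehydrogenation, desilylation and deprotection.
- In its favour: the polarisation of the diene (nucleophilic terminus next to the silyloxy carbon) places the ester para to the oxygen as required, and no metal is needed.
- Against it here: ring D with all three substituents can be bought, so building it is poor economy. Attaching the four-carbon unit of A5 to C6 still requires a C6-selective C–C bond formation on the flavone, which this plan does not address. The diene bears a 2,6-dimethoxyaryl group that twists and shields it, the silyl enol ether is hydrolytically labile, and an extra oxidation is needed to reach the arene.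
- Structure: it leaves the C6/C8 problem open, which the bridge solves.
- Mechanism: a thermal cycloaddition is simpler than a seven-membered palladacycle and is its equal or better in predictability of the ring-forming event.
- Step economy: it is longer.
- Where it is better: the D4 oxygen is freed with fluoride, a gentler unmasking than the Lewis-acid cleavage of the bridge.

Alternative 3: The cut takes ring D apart at D2–D3 and D4–D5. Forward, methyl coumalate A9 and the flavonyl ynol ether A8 would combine in an inverse-demand cycloaddition, and loss of CO2 from the bridged lactone would give the arene A7 directly.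
- In its favour: no oxidation step is needed, and the polarities match. The flavone-bearing alkyne carbon is the nucleophilic one and should bond to C6 of A9, which puts the ethoxy group para to the ester.
- Against it here: A8 must come from a 6-halogenated flavone, so the C6/C8 selection returns. Ethyl ynol ethers lose ethene on heating and are acid-sensitive, yet an alkyne flanked by two ortho methoxy groups will need heat to react.
- Structure: the difficult regiochemistry on ring A is again left to an earlier step.
- Mechanism: a cycloaddition–cycloreversion is clean when it proceeds, but its thermal window here is narrow.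
- Step economy: it is longer up to A7.
- Where it is equal or better: A7 is a fully protected target, so the endgame (BBr3, then ester hydrolysis) equals the chosen one in length, and it gives aromatic ring D more directly than Alternative 2.

Key step: step 4

## Route

Step 1
Reactants: 1 apigenin, 5,7-dihydroxy-2-(4-hydroxyphenyl)-4H-chromen-4-one
Product: 2 5-hydroxy-7-methoxy-2-(4-methoxyphenyl)-4H-chromen-4-one
Conditions: MeI (2.3 equiv), K2CO3 (2.5 equiv), acetone, reflux
Reagents that add atoms: iodomethane, CI
Why: Williamson O-methylation; the 7- and 4'-hydroxyls are the acidic, unencumbered phenols, whereas the 5-hydroxyl is held in a hydrogen bond to the C4 carbonyl and is the last to be deprotonated by K2CO3, so with a limited amount of MeI the reaction should stop at the 7,4'-dimethyl ether.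

Step 2
Reactants: 3 methyl 3-bromo-4-hydroxybenzoate
Product: 4 methyl 3-bromo-4-[(methylsulfanyl)methoxy]benzoate
Conditions: NaH, DMF, 0 °C; ClCH2SMe, NaI (cat.), rt
Reagents that add atoms: chloromethyl methyl sulfide, CSCCl
Why: Williamson etherification of the sodium phenoxide with the iodide formed in the flask from ClCH2SMe and NaI (Finkelstein exchange); the ester and the aryl bromide are inert to NaH at this temperature, and the O,S-acetal is a stable, storable precursor of the chloromethyl ether.

Step 3
Reactants: 4 methyl 3-bromo-4-[(methylsulfanyl)methoxy]benzoate; 2 5-hydroxy-7-methoxy-2-(4-methoxyphenyl)-4H-chromen-4-one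
Product: 6 methyl 3-bromo-4-({[7-methoxy-2-(4-methoxyphenyl)-4-oxo-4H-chromen-5-yl]oxy}methoxy)benzoate, via methyl 3-bromo-4-(chloromethoxy)benzoate 5 (not isolated)
Conditions: 4 (1.3 equiv), SO2Cl2, CH2Cl2, 0 °C; volatiles removed; then sodium salt of 2 (NaH, DMF), 0 °C to rt
Reagents that add atoms: none
Why: SO2Cl2 chlorinates sulfur, the chlorosulfonium ion fragments to the aryloxymethyl oxocarbenium ion and MeSCl, and chloride capture gives the α-chloro ether 5, whose ring is too deactivated by ester and bromine to be chlorinated. After removal of the volatiles the sodium phenoxide of 2, freed from its chelate by NaH, displaces chloride (Williamson-type O-alkylation by an α-chloro ether) to give the mixed diaryl formaldehyde acetal. 2 has only this one hydroxyl, so no site selectivity is required.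

Step 4
Reactants: 6 methyl 3-bromo-4-({[7-methoxy-2-(4-methoxyphenyl)-4-oxo-4H-chromen-5-yl]oxy}methoxy)benzoate
Product: 7 methylene-bridged biaryl: methyl 4-hydroxy-3-[5-hydroxy-7-methoxy-2-(4-methoxyphenyl)-4-oxo-4H-chromen-6-yl]benzoate in which the two hydroxyl oxygens (O5 of the flavone and the oxygen on D4) are joined by one CH2 group (flavone-fused dibenzo[d,f][1,3]dioxepine)
Conditions: Pd(OAc)2 (10 mol %), PCy3·HBF4 (20 mol %), PivOH (30 mol %), K2CO3 (2.5 equiv), DMA (0.02 M), 120 °C, Ar
Reagents that add atoms: none
Why: Pd(OAc)2 is reduced in the flask to zerovalent palladium, which adds oxidatively to the C–Br bond on D3; bromide on the divalent arylpalladium is exchanged for pivalate, which removes the C6 hydrogen while the Pd–C6 bond forms (concerted metalation–deprotonation), and reductive elimination from the diarylpalladium gives the C6–D3 bond and returns zerovalent palladium. The closest known reaction type is the palladium-catalysed intramolecular direct arylation of an arene C–H bond by a tethered aryl halide under carboxylate assistance, here in its less common seven-membered form. The one ring closed is the 1,3-dioxepine (C6, C5, O5, CH2, O, D4, D3), closed in a seven-membered mode by reductive elimination from an eight-membered palladacycle; the biaryl it contains is twisted, so the ring is not strained. No stereocentre is formed and the twisted axis of the bridged biaryl interconverts freely. The selectivity needed is C6 against C8 and ring closure against coupling between molecules. The first is secured by the substrate: the three-atom bridge starts at O5, whose only ortho C–H is C6 (the other ortho carbon is the ring-fusion carbon C4a, and C8 is para to C5 and out of reach), and the peri C4 carbonyl turns the O5 substituent toward the C6 side. The second is helped by high dilution, and the electron-rich PCy3 ligand keeps oxidative addition and C–H cleavage ahead of hydrodebromination. K2CO3 takes up the HBr, and the ester, the acetal, the methyl ethers and the pyranone are all stable to these weakly basic conditions.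

Step 5
Reactants: 7 methylene-bridged biaryl methyl ester
Product: 8 methylene-bridged biaryl acid: 4-hydroxy-3-[5-hydroxy-7-methoxy-2-(4-methoxyphenyl)-4-oxo-4H-chromen-6-yl]benzoic acid with O5 and the D4 oxygen joined by one CH2 group
Conditions: LiOH·H2O (4 equiv), THF–MeOH–H2O, 40 °C; then 1 M HCl to pH 2
Reagents that add atoms: lithium hydroxide, [Li+].[OH-]
Why: Saponification (acyl substitution by hydroxide, whose oxygen ends in the carboxyl group); the diaryl acetal, the aryl methyl ethers and the biaryl are stable to aqueous base. The step is placed here because O5 is still locked in the bridge, so that even a reversible opening of ring C by hydroxide could only close again onto O1 and the aryl group cannot move to C8.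

Step 6
Reactants: 8 methylene-bridged biaryl acid
Product: 9 3-[5,7-dihydroxy-2-(4-hydroxyphenyl)-4-oxo-4H-chromen-6-yl]-4-hydroxybenzoic acid
Conditions: BBr3 (10 equiv), CH2Cl2, −78 °C to rt; ice-water quench
Reagents that add atoms: none
Why: Lewis-acid dealkylation: BBr3 coordinates each ether oxygen and bromide attacks the methyl or methylene carbon, which cleaves both methyl ethers and both C–O bonds of the bridge; the acid is carried as its acyloxyborane and all O–B bonds are hydrolysed on quench. No hot protic acid is used and the quench is cold and free of methanol, which should avoid Wessely–Moser isomerisation and re-esterification.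

## Compound list

1 | apigenin, 5,7-dihydroxy-2-(4-hydroxyphenyl)-4H-chromen-4-one | O=c1cc(-c2ccc(O)cc2)oc2cc(O)cc(O)c12 | starting material
2 | 5-hydroxy-7-methoxy-2-(4-methoxyphenyl)-4H-chromen-4-one | COc1ccc(-c2cc(=O)c3c(O)cc(OC)cc3o2)cc1 | intermediate
3 | methyl 3-bromo-4-hydroxybenzoate | COC(=O)c1ccc(O)c(Br)c1 | starting material
4 | methyl 3-bromo-4-[(methylsulfanyl)methoxy]benzoate | COC(=O)c1ccc(OCSC)c(Br)c1 | intermediate
5 | methyl 3-bromo-4-(chloromethoxy)benzoate | COC(=O)c1ccc(OCCl)c(Br)c1 | intermediate
6 | methyl 3-bromo-4-({[7-methoxy-2-(4-methoxyphenyl)-4-oxo-4H-chromen-5-yl]oxy}methoxy)benzoate | COC(=O)c1ccc(OCOc2cc(OC)cc3oc(-c4ccc(OC)cc4)cc(=O)c23)c(Br)c1 | intermediate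
7 | methylene-bridged biaryl methyl ester (O5 and the D4 oxygen joined by CH2, C6 bonded to D3, 7-OMe and 4'-OMe kept) | COC(=O)c1ccc2OCOc3c(c(OC)cc4oc(-c5ccc(OC)cc5)cc(=O)c34)-c2c1 | intermediate
8 | methylene-bridged biaryl carboxylic acid (as 7, with CO2H in place of CO2Me) | O=C(O)c1ccc2OCOc3c(c(OC)cc4oc(-c5ccc(OC)cc5)cc(=O)c34)-c2c1 | intermediate
9 | 3-[5,7-dihydroxy-2-(4-hydroxyphenyl)-4-oxo-4H-chromen-6-yl]-4-hydroxybenzoic acid | O=C(O)c1ccc(O)c(-c2c(O)cc3oc(-c4ccc(O)cc4)cc(=O)c3c2O)c1 | target

## Step count and least certain steps

Total step count: 6. Longest linear sequence: 5 steps (3 → 4 → 6 → 7 → 8 → 9, steps 2 to 6); the second branch is one step (1 → 2) and joins at step 3.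

Step 4 (key step). The seven-membered C–H cleavage at the crowded C6 position may be slower than reduction of the C–Br bond or than arylation between molecules, so that debrominated acetal or oligomers form instead of the bridged biaryl. Fallback, which replaces the tethered C–H arylation by an intermolecular cross-coupling: it sets out from 2, which is iodinated ortho to the free 5-hydroxyl (benzyltrimethylammonium dichloroiodate, CaCO3, CH2Cl2–MeOH) to 5-hydroxy-6-iodo-7-methoxy-2-(4-methoxyphenyl)-4H-chromen-4-one F1. Suzuki–Miyaura coupling of F1 with purchasable [2-methoxy-5-(methoxycarbonyl)phenyl]boronic acid (Pd(OAc)2, SPhos, K3PO4, toluene–water, 90 °C) would give methyl 3-[5-hydroxy-7-methoxy-2-(4-methoxyphenyl)-4-oxo-4H-chromen-6-yl]-4-methoxybenzoate F2. LiOH hydrolysis to 3-[5-hydroxy-7-methoxy-2-(4-methoxyphenyl)-4-oxo-4H-chromen-6-yl]-4-methoxybenzoic acid F3 and BBr3 cleavage of its three methyl ethers bring the sequence back to the route at 9. The price is that site selectivity then rests on the iodination (C6 against C8) and would have to be proven on F1.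

Step 3. The chloro ether may be lost to hydrolysis or to self-condensation before the sluggish, hindered phenoxide of 2 captures it, and incomplete removal of MeSCl would lead to sulfenylation of ring A. Fallback, which reverses the roles of nucleophile and electrophile: it sets out from 2, which is alkylated with ClCH2SMe (NaH, NaI, DMF; a small, stable electrophile that can be used in excess) to 7-methoxy-2-(4-methoxyphenyl)-5-[(methylsulfanyl)methoxy]-4H-chromen-4-one F4. SO2Cl2 at −78 °C in CH2Cl2, with cyclohexene present to take up the sulfenyl chloride, would convert F4 into 5-(chloromethoxy)-7-methoxy-2-(4-methoxyphenyl)-4H-chromen-4-one F5. F5 is then displaced by the unhindered sodium phenoxide of 3 (NaH, DMF), and the sequence comes back to the route at 6.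

Step 6. Three processes threaten this step: Friedel–Crafts capture of the one-carbon electrophile released from the bridge by the newly freed, electron-rich ring A; acid-promoted opening and reclosure of ring C during a warm or slow quench, with migration of the aryl group to C8; and incomplete dealkylation. Fallback, which stages the unmasking over two different mechanisms: it sets out from 8, whose bridge alone is cleaved by BCl3 (CH2Cl2, −78 to 0 °C; chelation at the peri carbonyl assists, and ordinary aryl methyl ethers are spared) while ring A is still deactivated as a boron chelate. This would give 4-hydroxy-3-[5-hydroxy-7-methoxy-2-(4-methoxyphenyl)-4-oxo-4H-chromen-6-yl]benzoic acid F6. The two remaining methyl ethers are then removed by nucleophilic demethylation with NaSEt in DMF at 120 °C, under basic and acid-free conditions, and the sequence comes back to the route at 9.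

Step 1. Methylation may not stop cleanly at the dimethyl stage, and the low solubility of 1 makes over- and under-alkylation harder to control. Fallback, which replaces selective non-alkylation by selective dealkylation: it sets out from 1, which is methylated exhaustively (MeI in excess, K2CO3, DMF, 60 °C) to 5,7-dimethoxy-2-(4-methoxyphenyl)-4H-chromen-4-one F7. BCl3 in CH2Cl2 at 0 °C then removes only the methyl group on O5 through chelation with the C4 carbonyl, and the sequence comes back to the route at 2.

## Further compounds

F1 | step 4 | 5-hydroxy-6-iodo-7-methoxy-2-(4-methoxyphenyl)-4H-chromen-4-one | COc1ccc(-c2cc(=O)c3c(O)c(I)c(OC)cc3o2)cc1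
F2 | step 4 | methyl 3-[5-hydroxy-7-methoxy-2-(4-methoxyphenyl)-4-oxo-4H-chromen-6-yl]-4-methoxybenzoate | COC(=O)c1ccc(OC)c(-c2c(OC)cc3oc(-c4ccc(OC)cc4)cc(=O)c3c2O)c1
F3 | step 4 | 3-[5-hydroxy-7-methoxy-2-(4-methoxyphenyl)-4-oxo-4H-chromen-6-yl]-4-methoxybenzoic acid | O=C(O)c1ccc(OC)c(-c2c(OC)cc3oc(-c4ccc(OC)cc4)cc(=O)c3c2O)c1
F4 | step 3 | 7-methoxy-2-(4-methoxyphenyl)-5-[(methylsulfanyl)methoxy]-4H-chromen-4-one | COc1ccc(-c2cc(=O)c3c(OCSC)cc(OC)cc3o2)cc1
F5 | step 3 | 5-(chloromethoxy)-7-methoxy-2-(4-methoxyphenyl)-4H-chromen-4-one | COc1ccc(-c2cc(=O)c3c(OCCl)cc(OC)cc3o2)cc1
F6 | step 6 | 4-hydroxy-3-[5-hydroxy-7-methoxy-2-(4-methoxyphenyl)-4-oxo-4H-chromen-6-yl]benzoic acid | O=C(O)c1ccc(O)c(-c2c(OC)cc3oc(-c4ccc(OC)cc4)cc(=O)c3c2O)c1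
F7 | step 1 | 5,7-dimethoxy-2-(4-methoxyphenyl)-4H-chromen-4-one | COc1ccc(-c2cc(=O)c3c(OC)cc(OC)cc3o2)cc1
A1 | alternative 1 | tert-butyl 3-{4-hydroxy-2,6-dimethoxy-3-[3-(4-methoxyphenyl)prop-2-ynoyl]phenyl}-4-methoxybenzoate | CC(C)(C)OC(=O)c1ccc(OC)c(-c2c(OC)cc(O)c(C(=O)C#Cc3ccc(OC)cc3)c2OC)c1
A2 | alternative 1 | tert-butyl 3-[2,6-dimethoxy-4-(trifluoromethanesulfonyloxy)-3-(trimethylsilyl)phenyl]-4-methoxybenzoate | CC(C)(C)OC(=O)c1ccc(OC)c(-c2c(OC)cc(OS(=O)(=O)C(F)(F)F)c([Si](C)(C)C)c2OC)c1
A3 | alternative 1 | 3-(4-methoxyphenyl)prop-2-ynoic acid | COc1ccc(C#CC(=O)O)cc1
A4 | alternative 2 | methyl 4-(tert-butyldimethylsilyloxy)-5-[5,7-dimethoxy-2-(4-methoxyphenyl)-4-oxo-4H-chromen-6-yl]cyclohexa-1,4-diene-1-carboxylate | COC(=O)C1=CCC(O[Si](C)(C)C(C)(C)C)=C(C1)c1c(OC)cc2oc(-c3ccc(OC)cc3)cc(=O)c2c1OC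
A5 | alternative 2 | 6-[3-(tert-butyldimethylsilyloxy)buta-1,3-dien-2-yl]-5,7-dimethoxy-2-(4-methoxyphenyl)-4H-chromen-4-one | C=C(O[Si](C)(C)C(C)(C)C)C(=C)c1c(OC)cc2oc(-c3ccc(OC)cc3)cc(=O)c2c1OC
A6 | alternative 2 | methyl propiolate | C#CC(=O)OC
A7 | alternative 3 | methyl 3-[5,7-dimethoxy-2-(4-methoxyphenyl)-4-oxo-4H-chromen-6-yl]-4-ethoxybenzoate | CCOc1ccc(C(=O)OC)cc1-c1c(OC)cc2oc(-c3ccc(OC)cc3)cc(=O)c2c1OC
A8 | alternative 3 | 6-(ethoxyethynyl)-5,7-dimethoxy-2-(4-methoxyphenyl)-4H-chromen-4-one | CCOC#Cc1c(OC)cc2oc(-c3ccc(OC)cc3)cc(=O)c2c1OC
A9 | alternative 3 | methyl coumalate (methyl 2-oxo-2H-pyran-5-carboxylate) | COC(=O)C1=COC(=O)C=C1
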